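Ring C of the target ties O1 to the benzylic C2 and C3 to C4, with O1 and C4 on neighbouring carbons (C8a, C4a) of ring A. One extra formyl carbon on C3 makes this ring the oxa-Michael–aldol condensation product of a salicylaldehyde (O1, C8a, C4a, C4) and a cinnamaldehyde (C2, C3, CHO).
Retrosynthesis: take off the two MOM groups, put CHO back on C3 and unsaturation back at C3=C4, then cut O1–C2 and C3–C4. Ring A goes back through C4a–CHO, C8a–O and C6–prenyl cuts to resorcinol, and ring B through the enal alkene to 3,5-dimethoxybenzaldehyde.
Forward: rings A and B are bought. Ring A is dressed in five steps through mirror-symmetric intermediates, which fixes prenyl at C6; ring B is homologated in one step; ring C, the only ring made, closes in step 7.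
C2 is the only stereocentre. It is set in step 7 by an (R)-diphenylprolinol silyl ether catalyst and no later step breaks a bond at it.
C3=C4 is saturated before the temporary formyl carbon is excised, so the heated decarbonylation acts on a chromane with no electrocyclic path to racemisation. MOM cleavage ends the route.

Key step: step 7

Assumption: the SMILES is read as (2R). The usual steric-shielding model for iminium ions of diarylprolinol silyl ethers is taken to hold for enal 12, and this calls for the (R)-configured amine.

Step 1
Reactants: 1 resorcinol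
Product: 2 1,3-bis(methoxymethoxy)benzene
Conditions: MOMCl (2.5 equiv), N,N-diisopropylethylamine (DIPEA, 3 equiv), CH2Cl2, 0 °C to rt
Reagents that add atoms: chloromethyl methyl ether (MOMCl), COCCl
Why: Base-mediated O-alkylation of both phenols with a reactive α-chloro ether (MOM protection) should be clean, and these acetals direct the metalation of step 2 and withstand the base, boron, magnesium, amine and rhodium chemistry up to step 10.

Step 2
Reactants: 2 1,3-bis(methoxymethoxy)benzene; 3 prenyl bromide
Product: 5 1,3-bis(methoxymethoxy)-2-(3-methylbut-2-enyl)benzene, via 2-lithio arene 4 (not isolated)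
Conditions: n-BuLi (1.1 equiv), THF, 0 °C to rt; then 3 (1.2 equiv), −78 °C to rt
Reagents that add atoms: none
Why: Directed ortho-metalation removes the proton lying between the two coordinating OMOM groups, and aryllithium 4 displaces the primary allylic bromide of 3 in an SN2 alkylation, giving an arene with a mirror plane through C2 and C5.

Step 3
Reactants: 5 1,3-bis(methoxymethoxy)-2-(3-methylbut-2-enyl)benzene
Product: 6 2-[3,5-bis(methoxymethoxy)-4-(3-methylbut-2-enyl)phenyl]-4,4,5,5-tetramethyl-1,3,2-dioxaborolane
Conditions: [Ir(OMe)(cod)]2 (1.5 mol %), 4,4'-di-tert-butyl-2,2'-bipyridine (3 mol %), B2pin2 (1.0 equiv), THF, 65 °C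
Reagents that add atoms: bis(pinacolato)diboron, CC1(C)OB(OC1(C)C)B1OC(C)(C)C(C)(C)O1
Why: Iridium-catalysed aromatic C–H borylation (Hartwig–Miyaura type) is sterically governed and avoids C–H bonds ortho to a substituent, so only C5–H should react, while the trisubstituted prenyl alkene is too hindered for hydroboration by the pinacolborane formed.

Step 4
Reactants: 6 the aryl pinacol boronate
Product: 7 3,5-bis(methoxymethoxy)-4-(3-methylbut-2-enyl)phenol
Conditions: 30% aq H2O2, aq NaOH (1.1 equiv), THF, 0 °C to rt; aq NH4Cl
Reagents that add atoms: hydrogen peroxide, OO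
Why: Ipso-oxidation of the arylboronate (hydroperoxide adds to boron, the aryl group migrates from boron to oxygen, the borate ester hydrolyses) gives the phenol, and nucleophilic alkaline peroxide leaves the unactivated alkene and the base-stable MOM ethers alone.

Step 5
Reactants: 7 3,5-bis(methoxymethoxy)-4-(3-methylbut-2-enyl)phenol
Product: 10 6-hydroxy-2,4-bis(methoxymethoxy)-3-(3-methylbut-2-enyl)benzaldehyde, via chloromagnesium phenoxide 8 (not isolated), via salicyl alcohol 9 (not isolated)
Conditions: MgCl2 (2 equiv), Et3N (4 equiv), (CH2O)n (6 equiv), MeCN, 80 °C; cold dilute aq HCl work-up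
Reagents that add atoms: paraformaldehyde (reacts as formaldehyde), C=O
Why: In this Casnati–Skattebøl ortho-formylation, formaldehyde is delivered within magnesium phenoxide 8 to the ortho carbon and the salicyl alcohol stage 9 is oxidised in situ by hydride transfer to a second formaldehyde; only one aldehyde can form because the two ortho positions of 7 are mirror images and the para position is blocked.

Step 6
Reactants: 11 3,5-dimethoxybenzaldehyde
Product: 12 (E)-3-(3,5-dimethoxyphenyl)prop-2-enal
Conditions: Ph3P=CHCHO (1.05 equiv), toluene, 80 °C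
Reagents that add atoms: (triphenylphosphoranylidene)acetaldehyde, O=CC=P(c1ccccc1)(c1ccccc1)c1ccccc1
Why: Wittig olefination with a stabilised formyl ylide is E-selective, and a near-stoichiometric charge of ylide limits a second homologation of the product enal.

Step 7
Reactants: 10 6-hydroxy-2,4-bis(methoxymethoxy)-3-(3-methylbut-2-enyl)benzaldehyde; 12 (E)-3-(3,5-dimethoxyphenyl)prop-2-enal
Product: 13 (2S)-2-(3,5-dimethoxyphenyl)-5,7-bis(methoxymethoxy)-6-(3-methylbut-2-enyl)-2H-chromene-3-carbaldehyde
Conditions: 12 (1.2 equiv), (R)-2-[diphenyl(trimethylsilyloxy)methyl]pyrrolidine (20 mol %), 2-nitrobenzoic acid (20 mol %), 4 Å MS, toluene, rt, dark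
Reagents that add atoms: none
Why: The amine and 12 condense to an E-configured, s-trans iminium ion; the only free phenol oxygen of 10 adds to its β-carbon (O1–C2), the enamine so formed attacks the adjacent aryl aldehyde through its α-carbon (C3–C4), and loss of water followed by hydrolysis releases 13 and the amine. This is the known diarylprolinol silyl ether-catalysed oxa-Michael–aldol condensation domino of salicylaldehydes with cinnamaldehydes, applied here to a more electron-rich salicylaldehyde. Ring C closes in the aldol event as a 6-(enolexo)-exo-trig attack of C3 on the C4 carbonyl group, and the dehydration that follows makes the sequence irreversible. C2 is controlled by the catalyst: the C(Ph)2OSiMe3 arm of the (R)-amine covers the Si face of the β-carbon, O1 enters on the Re face, and the product is (S)-13, whose descriptor differs from that of the target only because C3 with its formyl group outranks the aryl ring. The step needs activation of one aldehyde only and a single site of O-attack: 12 alone can give a conjugated iminium ion, the aldehyde of 10 has no α-hydrogen and can act only as acceptor, the other two ring A oxygens are capped as MOM ethers, and the mirror symmetry of 7 has already fixed prenyl at C6. The acid co-catalyst and the sieves speed iminium turnover and dehydration so that the reversible oxa-Michael stage is drained quickly, and light is excluded because 2H-chromenes ring-open photochemically.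

Step 8
Reactants: 13 the (2S)-2H-chromene-3-carbaldehyde
Product: 15 (2R)-2-(3,5-dimethoxyphenyl)-5,7-bis(methoxymethoxy)-6-(3-methylbut-2-enyl)chromane-3-carbaldehyde as a mixture of C3 epimers, via triethylsilyl enol ether 14 (not isolated)
Conditions: Et3SiH (1.5 equiv), RhCl(PPh3)3 (3 mol %), toluene, rt to 45 °C, dark; then AcOH/THF/H2O, rt
Reagents that add atoms: none
Why: Rhodium-catalysed 1,4-hydrosilylation of an enal by a monohydrosilane puts hydrogen on C4 and silicon on the carbonyl oxygen, spares the isolated trisubstituted prenyl alkene, and passes through the neutral enol ether 14 rather than a metal enolate or enamine, so O1 is not expelled from C2 by β-elimination; mild acid hydrolysis then gives 15, whose C3 configuration is irrelevant because C3 ends as CH2 (the C2 descriptor changes from S to R by priority rules only).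

Step 9
Reactants: 15 the (2R)-chromane-3-carbaldehyde
Product: 16 (2R)-2-(3,5-dimethoxyphenyl)-5,7-bis(methoxymethoxy)-6-(3-methylbut-2-enyl)chromane
Conditions: RhCl(PPh3)3 (1.1 equiv), degassed toluene, 110 °C
Reagents that add atoms: none
Why: In the Tsuji–Wilkinson decarbonylation, oxidative addition of the formyl C–H bond to monovalent rhodium, extrusion of CO and C–H reductive elimination replace CHO by H at C3, both C3 epimers converge on one product, and C2 takes no part and cannot be lost thermally once ring C is saturated.

Step 10
Reactants: 16 the (2R)-bis-MOM flavan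
Product: 17 (2R)-2-(3,5-dimethoxyphenyl)-6-(3-methylbut-2-enyl)chromane-5,7-diol
Conditions: dilute HCl in MeOH, 0 °C to rt
Reagents that add atoms: none
Why: Acid-catalysed acetal exchange with methanol frees both phenols under the dilute, cool conditions customary for prenylated phenols, which keep the prenyl alkene from adding to the neighbouring hydroxyl groups, and C2 is safe because the ring B methoxy groups are meta to it and lend a C2 cation no support.

Compound list
1 | resorcinol | Oc1cccc(O)c1 | starting material
2 | 1,3-bis(methoxymethoxy)benzene | COCOc1cccc(OCOC)c1 | intermediate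
3 | prenyl bromide (1-bromo-3-methylbut-2-ene) | CC(C)=CCBr | starting material
4 | [2,6-bis(methoxymethoxy)phenyl]lithium | [Li]c1c(OCOC)cccc1OCOC | intermediate
5 | 1,3-bis(methoxymethoxy)-2-(3-methylbut-2-enyl)benzene | COCOc1cccc(OCOC)c1CC=C(C)C | intermediate
6 | 2-[3,5-bis(methoxymethoxy)-4-(3-methylbut-2-enyl)phenyl]-4,4,5,5-tetramethyl-1,3,2-dioxaborolane | COCOc1cc(B2OC(C)(C)C(C)(C)O2)cc(OCOC)c1CC=C(C)C | intermediate
7 | 3,5-bis(methoxymethoxy)-4-(3-methylbut-2-enyl)phenol | COCOc1cc(O)cc(OCOC)c1CC=C(C)C | intermediate
8 | chloromagnesium 3,5-bis(methoxymethoxy)-4-(3-methylbut-2-enyl)phenoxide | COCOc1cc(O[Mg]Cl)cc(OCOC)c1CC=C(C)C | intermediate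
9 | 2-(hydroxymethyl)-3,5-bis(methoxymethoxy)-4-(3-methylbut-2-enyl)phenol (present as its magnesium salt, drawn neutral) | COCOc1cc(O)c(CO)c(OCOC)c1CC=C(C)C | intermediate
10 | 6-hydroxy-2,4-bis(methoxymethoxy)-3-(3-methylbut-2-enyl)benzaldehyde | COCOc1cc(O)c(C=O)c(OCOC)c1CC=C(C)C | intermediate
11 | 3,5-dimethoxybenzaldehyde | COc1cc(C=O)cc(OC)c1 | starting material
12 | (E)-3-(3,5-dimethoxyphenyl)prop-2-enal | COc1cc(OC)cc(/C=C/C=O)c1 | intermediate
13 | (2S)-2-(3,5-dimethoxyphenyl)-5,7-bis(methoxymethoxy)-6-(3-methylbut-2-enyl)-2H-chromene-3-carbaldehyde | COc1cc(OC)cc([C@H]2C(C=O)=Cc3c(cc(OCOC)c(CC=C(C)C)c3OCOC)O2)c1 | intermediate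
14 | (2S)-2-(3,5-dimethoxyphenyl)-5,7-bis(methoxymethoxy)-6-(3-methylbut-2-enyl)-3-[(triethylsilyloxy)methylidene]chromane, enol ether geometry not defined | COc1cc(OC)cc([C@H]2C(=CO[Si](CC)(CC)CC)Cc3c(cc(OCOC)c(CC=C(C)C)c3OCOC)O2)c1 | intermediate
15 | (2R)-2-(3,5-dimethoxyphenyl)-5,7-bis(methoxymethoxy)-6-(3-methylbut-2-enyl)chromane-3-carbaldehyde, both C3 epimers | COc1cc(OC)cc([C@H]2C(C=O)Cc3c(cc(OCOC)c(CC=C(C)C)c3OCOC)O2)c1 | intermediate
16 | (2R)-2-(3,5-dimethoxyphenyl)-5,7-bis(methoxymethoxy)-6-(3-methylbut-2-enyl)chromane | COc1cc(OC)cc([C@H]2CCc3c(cc(OCOC)c(CC=C(C)C)c3OCOC)O2)c1 | intermediate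
17 | (2R)-2-(3,5-dimethoxyphenyl)-6-(3-methylbut-2-enyl)chromane-5,7-diol | COc1cc(OC)cc([C@H]2CCc3c(cc(O)c(CC=C(C)C)c3O)O2)c1 | target

Total step count: 10. Longest linear sequence: 9 (steps 1–5, then 7–10).

Steps most likely to fail

Step 7. The aldol closure must attack an aldehyde that carries three oxygen donors and two ortho substituents. It may be slow enough for the reversible oxa-Michael addition to equilibrate, so that conversion stalls and facial selectivity erodes. The fallback sets C2 by ketone reduction and closes O1–C2 by SN2 displacement.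
- It sets out from 10. Claisen–Schmidt condensation with commercial 3,5-dimethoxyacetophenone (KOH, EtOH) should give (E)-1-(3,5-dimethoxyphenyl)-3-[6-hydroxy-2,4-bis(methoxymethoxy)-3-(3-methylbut-2-enyl)phenyl]prop-2-en-1-one F1.
- Conjugate reduction with [(Ph3P)CuH]6 in wet toluene leaves the prenyl alkene alone and gives 1-(3,5-dimethoxyphenyl)-3-[6-hydroxy-2,4-bis(methoxymethoxy)-3-(3-methylbut-2-enyl)phenyl]propan-1-one F2. The phenol consumes one extra hydride equivalent.
- Noyori asymmetric transfer hydrogenation with RuCl[(S,S)-TsDPEN](p-cymene) in HCO2H/Et3N gives (1S)-1-(3,5-dimethoxyphenyl)-3-[6-hydroxy-2,4-bis(methoxymethoxy)-3-(3-methylbut-2-enyl)phenyl]propan-1-ol F3.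
- Intramolecular Mitsunobu etherification (PPh3, DIAD, THF, 0 °C) inverts the carbinol centre and comes back to the route at 16.

Step 8. Hydride delivery to C4 may fail or turn into 1,2-addition. The enal is the acceptor end of a push–pull system fed by O1 and both MOM-protected oxygens, C4 is flanked by the C5 OMOM group, and the catalyst may be consumed by decarbonylation. The fallback inverts the order of events.
- It sets out from 13. Stoichiometric RhCl(PPh3)3 in benzene at 80 °C in the dark, the lowest practicable temperature, excises the formyl group first and gives (2R)-2-(3,5-dimethoxyphenyl)-5,7-bis(methoxymethoxy)-6-(3-methylbut-2-enyl)-2H-chromene F4.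
- Diimide generated at rt from 2-nitrobenzenesulfonylhydrazide and Et3N in CH2Cl2 should reduce the cis-disubstituted C3=C4 bond faster than the trisubstituted prenyl alkene, coming back at 16.
- The enantiomeric purity has to be checked after the heated step, because thermal electrocyclic opening of ring C can erode C2.

Step 9. CO extrusion from the branched acyl complex may be slow. β-Hydride elimination from the secondary alkylrhodium hydride, or migration of the prenyl double bond on long heating, may then compete. The fallback removes the carbon as CO2 by a radical path at rt.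
- It sets out from 15. Pinnick oxidation (NaClO2, NaH2PO4, excess 2-methylbut-2-ene, t-BuOH/H2O) gives (2R)-2-(3,5-dimethoxyphenyl)-5,7-bis(methoxymethoxy)-6-(3-methylbut-2-enyl)chromane-3-carboxylic acid F5.
- Coupling with 1-hydroxypyridine-2(1H)-thione and N,N'-dicyclohexylcarbodiimide in CH2Cl2 in the dark gives its 2-thioxopyridin-1(2H)-yl ester F6.
- Barton decarboxylation (t-BuSH, visible light, toluene, rt) lets the fast hydrogen donor capture the C3 radical before the C2–O1 bond can fragment, and comes back at 16.

Further compounds
F1 | step 7 | (E)-1-(3,5-dimethoxyphenyl)-3-[6-hydroxy-2,4-bis(methoxymethoxy)-3-(3-methylbut-2-enyl)phenyl]prop-2-en-1-one | COc1cc(OC)cc(C(=O)/C=C/c2c(O)cc(OCOC)c(CC=C(C)C)c2OCOC)c1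
F2 | step 7 | 1-(3,5-dimethoxyphenyl)-3-[6-hydroxy-2,4-bis(methoxymethoxy)-3-(3-methylbut-2-enyl)phenyl]propan-1-one | COc1cc(OC)cc(C(=O)CCc2c(O)cc(OCOC)c(CC=C(C)C)c2OCOC)c1
F3 | step 7 | (1S)-1-(3,5-dimethoxyphenyl)-3-[6-hydroxy-2,4-bis(methoxymethoxy)-3-(3-methylbut-2-enyl)phenyl]propan-1-ol | COc1cc(OC)cc([C@@H](O)CCc2c(O)cc(OCOC)c(CC=C(C)C)c2OCOC)c1
F4 | step 8 | (2R)-2-(3,5-dimethoxyphenyl)-5,7-bis(methoxymethoxy)-6-(3-methylbut-2-enyl)-2H-chromene | COc1cc(OC)cc([C@H]2C=Cc3c(cc(OCOC)c(CC=C(C)C)c3OCOC)O2)c1
F5 | step 9 | (2R)-2-(3,5-dimethoxyphenyl)-5,7-bis(methoxymethoxy)-6-(3-methylbut-2-enyl)chromane-3-carboxylic acid, both C3 epimers | COc1cc(OC)cc([C@H]2C(C(=O)O)Cc3c(cc(OCOC)c(CC=C(C)C)c3OCOC)O2)c1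
F6 | step 9 | 2-thioxopyridin-1(2H)-yl (2R)-2-(3,5-dimethoxyphenyl)-5,7-bis(methoxymethoxy)-6-(3-methylbut-2-enyl)chromane-3-carboxylate, both C3 epimers | COc1cc(OC)cc([C@H]2C(C(=O)On4ccccc4=S)Cc3c(cc(OCOC)c(CC=C(C)C)c3OCOC)O2)c1
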